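**Plan**

- Bonds cut, in retrosynthetic order: the seven ArO–benzyl bonds; C3–OH of the lower unit (from a C3=C4 alkene); C2–C3 and C4–C4a of the lower pyran ring together (formal [4+2] of an O-aryl oxocarbenium ion with phenyl vinyl sulfide); O1–C2 of that ring (O-alkylation of a phenol); C4(upper)–C8(lower) (aryl-metal addition to a flavanone, then hydride); C2–aryl of the upper unit (conjugate addition to a chromone).
- Forward order: the upper pyranone ring is bought as a chromone and receives its ring B; ring A of the lower unit is attached at C4 of the upper unit; the lower ring B arrives as an aldehyde carbon on the phenol oxygen; ring C of the lower unit closes last, followed by C3=C4, C3–OH and debenzylation.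
- Enabling feature: in the lower unit O1 is an aryl ether oxygen on ring A, its ortho carbon C4a is unsubstituted and activated by the oxygens on C5 and C7, and C2 is an O-benzylic carbon on the electron-rich ring B. The cation C4a=C8a–O1(+)=C2 is therefore an accessible 2-oxadiene that an alkene C3=C4 can span.
- Stereochemistry: upper C2 (S) from the chiral ligand in the conjugate addition; upper C4 (S, 2,4-cis) from axial hydride delivery to the C4 cation; lower C2 (R) from the chiral counter-anion in the key step; lower C3 (S, 2,3-trans) from hydroboration anti to the C2 aryl group.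

Key step: step 7

Assumption: the sense of induction of the ligand in step 2 (taken by analogy with β-arylation of cyclic enones) is not secured by precedent on these substrates; if a first run gives the C2 epimer, the antipodal ligand is used. Step 7 is written for the enantiomer of the chiral acid that gives 14, to be identified from a first run.

**Step 1**
Reactants: 1 7-hydroxy-4H-chromen-4-one
Product: 2 7-(benzyloxy)-4H-chromen-4-one
Conditions: BnBr, K2CO3, acetone, reflux
Reagents that add atoms: benzyl bromide, BrCc1ccccc1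
Why: Williamson etherification of the acidic 7-hydroxyl group, under conditions too weakly nucleophilic to open the pyranone ring.

**Step 2**
Reactants: 2 7-(benzyloxy)-4H-chromen-4-one; 3 [3,4-bis(benzyloxy)phenyl]boronic acid
Product: 4 (2S)-7-(benzyloxy)-2-[3,4-bis(benzyloxy)phenyl]chroman-4-one
Conditions: Pd(OCOCF3)2 (5 mol %), (R)-4-tert-butyl-2-(pyridin-2-yl)-4,5-dihydrooxazole (6 mol %), NH4PF6 (30 mol %), H2O (5 equiv), ClCH2CH2Cl, 60 °C
Reagents that add atoms: none
Why: Pd-catalysed asymmetric conjugate addition of an arylboronic acid to a chromone, in which the pyridine–oxazoline ligand selects the face of C2 and should set the (2S) centre.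

**Step 3**
Reactants: 5 3,5-bis(benzyloxy)phenol
Product: 6 3,5-bis(benzyloxy)-2-bromophenol
Conditions: N-bromosuccinimide (1.0 equiv), i-Pr2NH (10 mol %), CH2Cl2, –78 → 0 °C
Reagents that add atoms: N-bromosuccinimide, O=C1CCC(=O)N1Br
Why: amine-mediated electrophilic bromination of a phenol, delivered ortho to the hydroxyl group through the hydrogen-bonded N-bromoamine; the two ortho positions are equivalent.

**Step 4**
Reactants: 6 3,5-bis(benzyloxy)-2-bromophenol; 4 (2S)-flavanone
Product: 7 (2S)-4-aryl-flavan-4-ol (both C4 epimers)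
Conditions: 6, n-BuLi (1.0 equiv) then t-BuLi (2.0 equiv), THF, –78 °C; CeCl3, –78 °C; then 4, –78 → –20 °C; aq. NH4Cl
Reagents that add atoms: none
Why: bromine–lithium exchange on the lithium phenoxide and 1,2-addition of the derived organocerium reagent, which is nucleophilic but hardly basic and should add to the enolisable ketone without opening the pyranone ring; the carbinol centre forms as a mixture and becomes planar in step 5.

**Step 5**
Reactants: 7 (2S)-4-aryl-flavan-4-ol
Product: 8 3,5-bis(benzyloxy)-2-{(2S,4S)-7-(benzyloxy)-2-[3,4-bis(benzyloxy)phenyl]chroman-4-yl}phenol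
Conditions: Et3SiH (5 equiv), CF3CO2H (3 equiv), CH2Cl2, –40 → 0 °C
Reagents that add atoms: none
Why: ionic hydrogenation of a tertiary diarylcarbinol, in which the C4 cation should take hydride along the axial trajectory of the half-chair with the C2 aryl group equatorial (the course of hydride reduction of flavanones), so that the new aryl group ends equatorial and 2,4-cis (4S).

**Step 6**
Reactants: 8 cis-4-(2-hydroxyaryl)flavan; 9 3,4-bis(benzyloxy)benzaldehyde
Product: 11 O-aryl O-pivaloyl acetal of 9 on the phenol oxygen of 8 (both epimers at the acetal carbon), via α-chlorobenzyl pivalate 10 (not isolated)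
Conditions: 9, t-BuCOCl (1.05 equiv), ZnCl2 (2 mol %), CH2Cl2, 0 °C; then added to 8, NaH, THF/DMF, –20 → 20 °C; filtration through basic alumina
Reagents that add atoms: pivaloyl chloride, CC(C)(C)C(Cl)=O
Why: ZnCl2-catalysed addition of an acyl chloride to an aldehyde gives the α-chloroalkyl ester, and Williamson-type O-alkylation of the sodium phenoxide by it (as with chloromethyl pivalate) gives the acylal; its stereogenic carbon becomes planar in step 7.

**Step 7**
Reactants: 11 O-aryl O-pivaloyl acetal; 12 phenyl vinyl sulfide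
Product: 14 lower-unit 4-(phenylsulfanyl)flavan (2S,4S in the new ring), via oxocarbenium ion 13 (not isolated)
Conditions: 12 (3 equiv), 3,3'-bis(2,4,6-triisopropylphenyl)-1,1'-binaphthalene-2,2'-diyl N-(trifluoromethylsulfonyl)phosphoramidate, (ArO)2P(=O)NHSO2CF3 (10 mol %, enantiomer chosen for the (2S) centre of the new ring), 4 Å molecular sieves, toluene, –40 °C
Reagents that add atoms: none
Why: Proposed new method: the acid ionises the acylal (pivalic acid leaves and the aryloxy group stays, because only that cation is stabilised by an ether oxygen) to the (E)-O-aryl oxocarbenium ion 13, a cationic 2-oxadiene C4a=C8a–O1(+)=C2 held as a contact ion pair with the chiral phosphoramidate; the CH2 terminus of 12 bonds to C2 and the sulfur-stabilised cation that results at C4 is captured by C4a, so that both bonds form in one asynchronous formal [4+2] cycloaddition. The closest known reactions are the oxa-Povarov reaction (aryl oxocarbenium ions with alkenes under stoichiometric SnCl4), the chiral-phosphoric-acid Povarov reaction of N-aryl imines with vinyl ethers and chiral-anion-controlled additions to oxocarbenium ions; what is new is their combination on an O-aryl acylal with a vinyl sulfide. The one ring formed, pyran ring C of the lower unit, closes by Friedel–Crafts attack of the arene carbon C4a on the thionium carbon C4, 6-exo-trig with respect to C=S(+) and endo with respect to the arene double bond. C2 is set in the first bond formation by the chiral anion, which shields one face of the planar cation (catalyst control; the flavanyl group on C8 may reinforce or oppose it), and C4 should follow as the 2,4-cis epimer from a chair-like closure with both substituents equatorial, which does not matter because C4 becomes sp2 in step 8. Regioselectivity is needed in the alkene (sulfur directs the cation to C4, so CH2 becomes C3), in the closure (C4a is the only free carbon ortho to O1, since C8 carries the upper unit and C6 cannot reach) and between O-alkylation by the alkene path and C-alkylation of ring A; the product must also survive the acid, which the 4-thioether secures where a 4-alkoxy group next to the 5,7-dioxygenated ring would ionise again.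

**Step 8**
Reactants: 14 lower-unit 4-(phenylsulfanyl)flavan
Product: 16 lower-unit (2S)-2H-chromene (flav-3-ene), via sulfoxide 15 (not isolated)
Conditions: 3-ClC6H4CO3H (1.0 equiv), CH2Cl2, –78 °C; then NaHCO3, toluene, 80 °C
Reagents that add atoms: none
Why: chemoselective sulfide oxidation and thermal syn-elimination of the sulfoxide, which can only take a hydrogen from C3 and therefore should give the C3=C4 alkene without touching C2.

**Step 9**
Reactants: 16 lower-unit (2S)-2H-chromene
Product: 18 hepta-O-benzyl ether of the target (2R,3S in the lower unit), via alkylborane 17 (not isolated)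
Conditions: BH3·THF, THF, 0 → 20 °C; then NaOH, H2O2, H2O, 0 °C
Reagents that add atoms: hydrogen peroxide, OO
Why: hydroboration–oxidation, in which boron should go to C3 (away from the arene-bearing C4 of the electron-rich styrene) on the face opposite the C2 aryl group and oxidation with retention gives the 2,3-trans (3S) alcohol, as in known conversions of flav-3-enes into 2,3-trans-flavan-3-ols.

**Step 10**
Reactants: 18 hepta-O-benzyl ether of the target
Product: 19 CNP0227165.3
Conditions: H2 (1 atm), Pd(OH)2/C, THF/MeOH, 20 °C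
Reagents that add atoms: none
Why: hydrogenolysis of the seven benzyl ethers, the usual last step for oligomeric flavans; the cyclic benzylic O1–C2 bonds are cleaved much more slowly than O-benzyl groups.

**Compound list**

1 | 7-hydroxy-4H-chromen-4-one | O=c1ccoc2cc(O)ccc12 | starting material
2 | 7-(benzyloxy)-4H-chromen-4-one | O=c1ccoc2cc(OCc3ccccc3)ccc12 | intermediate
3 | [3,4-bis(benzyloxy)phenyl]boronic acid | OB(O)c1ccc(OCc2ccccc2)c(OCc2ccccc2)c1 | starting material
4 | (2S)-7-(benzyloxy)-2-[3,4-bis(benzyloxy)phenyl]chroman-4-one | O=C1C[C@@H](c2ccc(OCc3ccccc3)c(OCc3ccccc3)c2)Oc2cc(OCc3ccccc3)ccc12 | intermediate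
5 | 3,5-bis(benzyloxy)phenol | Oc1cc(OCc2ccccc2)cc(OCc2ccccc2)c1 | starting material
6 | 3,5-bis(benzyloxy)-2-bromophenol | Oc1cc(OCc2ccccc2)cc(OCc2ccccc2)c1Br | intermediate
7 | (2S)-7-(benzyloxy)-4-[2,4-bis(benzyloxy)-6-hydroxyphenyl]-2-[3,4-bis(benzyloxy)phenyl]chroman-4-ol (C4 epimers) | C(Oc1ccc2c(c1)O[C@H](c1ccc(OCc3ccccc3)c(OCc3ccccc3)c1)CC2(O)c1c(OCc2ccccc2)cc(OCc2ccccc2)cc1O)c1ccccc1 | intermediate
8 | 3,5-bis(benzyloxy)-2-{(2S,4S)-7-(benzyloxy)-2-[3,4-bis(benzyloxy)phenyl]chroman-4-yl}phenol | C(Oc1ccc2c(c1)O[C@H](c1ccc(OCc3ccccc3)c(OCc3ccccc3)c1)C[C@@H]2c1c(OCc2ccccc2)cc(OCc2ccccc2)cc1O)c1ccccc1 | intermediate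
9 | 3,4-bis(benzyloxy)benzaldehyde | O=Cc1ccc(OCc2ccccc2)c(OCc2ccccc2)c1 | starting material
10 | chloro[3,4-bis(benzyloxy)phenyl]methyl 2,2-dimethylpropanoate (racemic) | CC(C)(C)C(=O)OC(Cl)c1ccc(OCc2ccccc2)c(OCc2ccccc2)c1 | intermediate (not isolated)
11 | [3,4-bis(benzyloxy)phenyl]{3,5-bis(benzyloxy)-2-[(2S,4S)-7-(benzyloxy)-2-[3,4-bis(benzyloxy)phenyl]chroman-4-yl]phenoxy}methyl 2,2-dimethylpropanoate (both acetal epimers) | C(Oc1ccc2c(c1)O[C@H](c1ccc(OCc3ccccc3)c(OCc3ccccc3)c1)C[C@@H]2c1c(OCc2ccccc2)cc(OCc2ccccc2)cc1OC(OC(=O)C(C)(C)C)c1ccc(OCc2ccccc2)c(OCc2ccccc2)c1)c1ccccc1 | intermediate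
12 | phenyl vinyl sulfide | C=CSc1ccccc1 | starting material
13 | O-aryl oxocarbenium ion from 11 (cation of the ion pair with the chiral phosphoramidate) | C(Oc1ccc2c(c1)O[C@H](c1ccc(OCc3ccccc3)c(OCc3ccccc3)c1)C[C@@H]2c1c(OCc2ccccc2)cc(OCc2ccccc2)cc1[O+]=Cc1ccc(OCc2ccccc2)c(OCc2ccccc2)c1)c1ccccc1 | intermediate (not isolated)
14 | (2S,4S)-5,7-bis(benzyloxy)-8-{(2S,4S)-7-(benzyloxy)-2-[3,4-bis(benzyloxy)phenyl]chroman-4-yl}-2-[3,4-bis(benzyloxy)phenyl]-4-(phenylsulfanyl)chromane | C(Oc1ccc2c(c1)O[C@H](c1ccc(OCc3ccccc3)c(OCc3ccccc3)c1)C[C@@H]2c1c(OCc2ccccc2)cc(OCc2ccccc2)c2c1O[C@H](c1ccc(OCc3ccccc3)c(OCc3ccccc3)c1)C[C@@H]2Sc1ccccc1)c1ccccc1 | intermediate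
15 | S-oxide of 14 (sulfoxide, both epimers at sulfur) | C(Oc1ccc2c(c1)O[C@H](c1ccc(OCc3ccccc3)c(OCc3ccccc3)c1)C[C@@H]2c1c(OCc2ccccc2)cc(OCc2ccccc2)c2c1O[C@H](c1ccc(OCc3ccccc3)c(OCc3ccccc3)c1)C[C@@H]2S(=O)c1ccccc1)c1ccccc1 | intermediate (not isolated)
16 | (2S)-5,7-bis(benzyloxy)-8-{(2S,4S)-7-(benzyloxy)-2-[3,4-bis(benzyloxy)phenyl]chroman-4-yl}-2-[3,4-bis(benzyloxy)phenyl]-2H-chromene | C(Oc1ccc2c(c1)O[C@H](c1ccc(OCc3ccccc3)c(OCc3ccccc3)c1)C[C@@H]2c1c(OCc2ccccc2)cc(OCc2ccccc2)c2c1O[C@H](c1ccc(OCc3ccccc3)c(OCc3ccccc3)c1)C=C2)c1ccccc1 | intermediate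
17 | C3-borane of 16 (monoalkylborane, boron trans to the C2 aryl group) | C(Oc1ccc2c(c1)O[C@H](c1ccc(OCc3ccccc3)c(OCc3ccccc3)c1)C[C@@H]2c1c(OCc2ccccc2)cc(OCc2ccccc2)c2c1O[C@H](c1ccc(OCc3ccccc3)c(OCc3ccccc3)c1)[C@@H](B)C2)c1ccccc1 | intermediate (not isolated)
18 | (2R,3S)-5,7-bis(benzyloxy)-8-{(2S,4S)-7-(benzyloxy)-2-[3,4-bis(benzyloxy)phenyl]chroman-4-yl}-2-[3,4-bis(benzyloxy)phenyl]chroman-3-ol | C(Oc1ccc2c(c1)O[C@H](c1ccc(OCc3ccccc3)c(OCc3ccccc3)c1)C[C@@H]2c1c(OCc2ccccc2)cc(OCc2ccccc2)c2c1O[C@H](c1ccc(OCc3ccccc3)c(OCc3ccccc3)c1)[C@@H](O)C2)c1ccccc1 | intermediate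
19 | (2R,3S)-2-(3,4-dihydroxyphenyl)-8-[(2S,4S)-2-(3,4-dihydroxyphenyl)-7-hydroxychroman-4-yl]chromane-3,5,7-triol (CNP0227165.3) | Oc1ccc2c(c1)O[C@H](c1ccc(O)c(O)c1)C[C@@H]2c1c(O)cc(O)c2c1O[C@H](c1ccc(O)c(O)c1)[C@@H](O)C2 | target

**Step count and risks**

Total steps: 10. Longest linear sequence: 9 steps (1, 2, 4, 5, 6, 7, 8, 9, 10); step 3 is a one-step branch.

Steps most likely to fail:

1. Step 7 (Proposed new method). What may go wrong: the ion pair gives too little facial control at C2, or the oxocarbenium ion alkylates ring A at carbon instead of being captured by the alkene. The fallback gives up the annulation and takes ring C of the lower unit from the chiral pool; it sets out from 4 and commercial (+)-catechin and returns at 18. (+)-Catechin is benzylated on its four phenols (BnBr, K2CO3, DMF) to 5,7,3',4'-tetra-O-benzyl-(+)-catechin F1. This is brominated at C8 (N-bromosuccinimide, CH2Cl2, –78 °C) to 8-bromo-5,7,3',4'-tetra-O-benzyl-(+)-catechin F2. F2 is converted into its dianion (MeLi for the 3-hydroxyl group, then t-BuLi, THF, –78 °C; CeCl3) and added to flavanone 4 to give the biflavanoid carbinol F3. Et3SiH/CF3CO2H then reduces F3 as in step 5 to 18.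

2. Step 4. What may go wrong: enolisation of the flavanone with β-elimination of the phenoxide (ring opening), which erodes the C2 configuration and consumes the aryl-metal; or slow addition of the doubly ortho-substituted nucleophile. The fallback avoids the flavanone and builds the upper pyran ring by cycloaddition; it sets out from 6 (with 9 and commercial 4-(benzyloxy)-2-hydroxybenzaldehyde) and returns at 8. Phenol 6 is O-allylated (allyl bromide, K2CO3, DMF) to 1-(allyloxy)-3,5-bis(benzyloxy)-2-bromobenzene F4. Bromine–lithium exchange (t-BuLi, THF, –78 °C) and addition to the sodium salt of 4-(benzyloxy)-2-hydroxybenzaldehyde gives the o-hydroxybenzhydrol F5. The chiral N-triflylphosphoramide of step 7 (as the enantiomer appropriate for (2S,4S)-F7) converts F5 into its ortho-quinone methide, which undergoes endo [4+2] cycloaddition with 3,4-bis(benzyloxy)styrene F6 (from 9 by Wittig methylenation with Ph3P=CH2) to give the cis-2,4-diarylchroman allyl ether F7. Pd(PPh3)4 and morpholine remove the allyl group to give 8.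

3. Step 5. What may go wrong: hydride delivery from the other face (2,4-trans epimer) or acid-induced opening of the pyran ring at C2. The fallback replaces ionic by catalytic syn-hydrogenation; it sets out from 7 and returns at 8. Carbinol 7 is dehydrated (pyridinium p-toluenesulfonate, toluene, 60 °C) to the (2S)-4-aryl-2H-chromene F8. F8 is hydrogenated with H2 and [Ir(cod)(py)(PCy3)]PF6 in CH2Cl2, which leaves benzyl ethers intact and should add hydrogen from the face opposite the C2 aryl group, giving 8.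

**Further compounds**

F1 | step 7 | (2R,3S)-5,7-bis(benzyloxy)-2-[3,4-bis(benzyloxy)phenyl]chroman-3-ol | c1c(OCc3ccccc3)cc(OCc3ccccc3)c2c1O[C@H](c1ccc(OCc3ccccc3)c(OCc3ccccc3)c1)[C@@H](O)C2
F2 | step 7 | (2R,3S)-5,7-bis(benzyloxy)-2-[3,4-bis(benzyloxy)phenyl]-8-bromochroman-3-ol | Brc1c(OCc3ccccc3)cc(OCc3ccccc3)c2c1O[C@H](c1ccc(OCc3ccccc3)c(OCc3ccccc3)c1)[C@@H](O)C2
F3 | step 7 | (2R,3S)-5,7-bis(benzyloxy)-8-{(2S)-7-(benzyloxy)-2-[3,4-bis(benzyloxy)phenyl]-4-hydroxychroman-4-yl}-2-[3,4-bis(benzyloxy)phenyl]chroman-3-ol (epimers at the carbinol carbon) | C(Oc1ccc2c(c1)O[C@H](c1ccc(OCc3ccccc3)c(OCc3ccccc3)c1)CC2(O)c1c(OCc2ccccc2)cc(OCc2ccccc2)c2c1O[C@H](c1ccc(OCc3ccccc3)c(OCc3ccccc3)c1)[C@@H](O)C2)c1ccccc1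
F4 | step 4 | 1-(allyloxy)-3,5-bis(benzyloxy)-2-bromobenzene | C=CCOc1cc(OCc2ccccc2)cc(OCc2ccccc2)c1Br
F5 | step 4 | [2-(allyloxy)-4,6-bis(benzyloxy)phenyl][4-(benzyloxy)-2-hydroxyphenyl]methanol (racemic) | OC(c1ccc(OCc2ccccc2)cc1O)c1c(OCC=C)cc(OCc2ccccc2)cc1OCc1ccccc1
F6 | step 4 | 3,4-bis(benzyloxy)styrene | C=Cc1ccc(OCc2ccccc2)c(OCc2ccccc2)c1
F7 | step 4 | (2S,4S)-4-[2-(allyloxy)-4,6-bis(benzyloxy)phenyl]-7-(benzyloxy)-2-[3,4-bis(benzyloxy)phenyl]chromane | C(Oc1ccc2c(c1)O[C@H](c1ccc(OCc3ccccc3)c(OCc3ccccc3)c1)C[C@@H]2c1c(OCc2ccccc2)cc(OCc2ccccc2)cc1OCC=C)c1ccccc1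
F8 | step 5 | 3,5-bis(benzyloxy)-2-{(2S)-7-(benzyloxy)-2-[3,4-bis(benzyloxy)phenyl]-2H-chromen-4-yl}phenol | C(Oc1ccc2c(c1)O[C@H](c1ccc(OCc3ccccc3)c(OCc3ccccc3)c1)C=C2c1c(OCc2ccccc2)cc(OCc2ccccc2)cc1O)c1ccccc1
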